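The earlier runs and the new flask were computed on assumed constants, noise included.

You cannot meet the whole charge of fresh partner at the start of these flasks, since it goes in at a steady rate over 8.0 h. Here is what you take over: substrate and coupling partner stand in the flask from the start, and fresh partner arrives at cD/tf, where cD is its whole charge per starting volume and tf the dosing time.

| flask | substrate | fresh partner | coupling partner | remark | time |
|---|---|---|---|---|---|
| beta | 0.48 M | 0.53 M (fed, over 8.0 h) | 0.72 M | run made earlier |  |
| theta | 0.48 M | 1.2 M (fed, over 8.0 h) | 0.72 M | run made earlier |  |
| dawn | 0.48 M | 0.200 M (fed, over 8.0 h) | 0.720 M |  | 8.0 h |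
| midnight | 0.48 M | 0.400 M (fed, over 8.0 h) | 0.720 M |  | 8.0 h |
| summer | 0.48 M | 0.800 M (fed, over 8.0 h) | 0.720 M |  | 8.0 h |
| spring | 0.48 M | 1.50 M (fed, over 8.0 h) | 0.720 M |  | 8.0 h |

- beta (time / h: target / %): 0.500: 1; 1.33: 3; 2.50: 4; 4.00: 19; 6.00: 29
- theta (time / h: target / %): 1.00: 0; 2.50: 10; 3.00: 13; 5.00: 20; 6.00: 21

(standard deviation of a reading: 1.5 percentage points)

- amount of target at the end, in percent of the substrate charged for dawn, midnight, summer, spring, in this order
- how that number moves from the first to the last of them (rises, then falls / rises all the way / hardly changes / falls, then rises / falls all the way)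

- the analysis behind the earlier runs scatters by 1.5 percentage points, standard deviation
- "hardly changes" means that all values lie within two and a half points (for a concentration: within two and a half percent of the largest)

Watch the crossing time t×, the hour at which the fresh partner fed, reckoned as if the feed ran on at its rate, equals cB, the coupling partner charged:

t× = cB·tf/cD

theta: 4.80 h; beta: 10.9 h

dawn: 28.8 h; midnight: 14.4 h; summer: 7.20 h; spring: 3.84 h

Theta crosses earlier than its last reading, and it reads 20 % at 5.00 h and 21 % at 6.00 h, a step within the scatter. Beta's t× lies later than its last reading and past the end of its feed, and beta is still climbing, from 19 % to 29 %.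

Written with the feed rate, t× is cB divided by cD/tf, so at fixed cB a faster feed brings the crossing earlier. Spring's crossing time is 3.84 h, earlier than the end, and summer's also falls inside the run. My own reckoning gives no numbers: I expect dawn and midnight still climbing at 8.0 h, and summer and spring flat or worse.

The forecast gives 12 %, 27 %, 31 % and 18 %, a row that rises, then falls: “So excess partner is wasted, or it kills the catalyst or the product.”

The flasks end at 22.5 %, 32.1 %, 24.6 % and 9.66 %, so the row rises, then falls, as forecast, but dawn ends higher and spring lower.

    fresh partner + target → over-reaction product (k = 1.30 × 10⁻⁴ M⁻¹ s⁻¹)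
    coupling partner + fresh partner → second intermediate (k = 2.30 × 10⁻⁴ M⁻¹ s⁻¹)
    substrate + coupling partner → open intermediate (k = 4.40 × 10⁻⁵ M⁻¹ s⁻¹)
    open intermediate + second intermediate → target (k = 0.00320 M⁻¹ s⁻¹)

Spring crosses at 3.84 h, and by 8.00 h its coupling partner, the limiting reagent there, stands at 4.00 % of its charge. That shortage is one part of spring's loss: without it, target ends at 36.4 % instead of 9.66 %. Dawn's t× of 28.8 h lies past its end, and dawn keeps 49.7 % of its coupling partner at 8.00 h. There the same change gains less, taking target from 22.5 % to 27.7 %. Dawn is held back more by the gradual adding of fresh partner and the length of the run, acting together: with the charge given at once target ends at 32.7 %, and with the run taken to 80.0 h at 32.9 %.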